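Readings and results stem from a simulated flask for an exercise; scatter was added.

Late in the earlier runs, at 10.0 min, Wednesday's flask holds 33.4% of target and Friday's 19.1%, a clear gap, though their starting material stands level at 63.2% and 62.8%. We therefore read each flask by two factors: the charge-minutes, which are the time integral of the free fraction of the charge, and the target made per charge-minute. The second factor is a pseudo-first-order constant, a capture constant times [partner].

| flask | starting material | partner | second substrate | remark | time |
|---|---|---|---|---|---|
| Wednesday's | 0.20 M (fed, over 8.0 min) | 1.1 equiv | 0.25 equiv | run made earlier; the fed solution adds 0.10 times the starting volume |  |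
| Friday's | 0.20 M (fed, over 8.0 min) | 1.1 equiv | 1 equiv | run made earlier; the fed solution adds 0.10 times the starting volume |  |
| larch | 0.20 M (fed, over 8.0 min) | 1.10 equiv | 0.500 equiv | the fed solution adds 0.10 times the starting volume | 8.0 min |
| cedar | 0.20 M | 1.10 equiv | 0.500 equiv | everything together at the start, the whole solution of starting material included, so that from the start the volume is larger by 0.10 times the starting volume | 2.0 min |

1. which of the two ends with the higher amount of target, in percent of the starting material charged ("neither" if they lie within 2 percentage points) (larch / cedar / neither)
2. target at the end, in percent of the starting material charged, larch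
3. target at the end, in percent of the starting material charged, cedar

- amounts and yields of target count idle adduct too
- charges are per starting volume, the dose included; the dosed solution carries all of it
- steps thought possible: starting material + partner -> target; second substrate + partner -> second product; starting material + second substrate -> cross product; partner + target <-> idle adduct
- percentages count the whole charge, also what has not yet gone in

| run | time / min | target / % | starting material / % |
|---|---|---|---|
| Wednesday's | 0.833 | 0.7 | 10.1 |
| Wednesday's | 1.33 | 1.9 | 15.6 |
| Wednesday's | 2.00 | 3.0 | 21.9 |
| Wednesday's | 4.00 | 9.0 | 39.5 |
| Wednesday's | 6.00 | 17.1 | 55.5 |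
| Wednesday's | 10.0 | 33.4 | 63.2 |
| Friday's | 1.50 | 2.0 | 15.2 |
| Friday's | 3.00 | 4.1 | 29.6 |
| Friday's | 5.00 | 8.3 | 45.7 |
| Friday's | 6.00 | 10.9 | 53.9 |
| Friday's | 8.00 | 14.6 | 69.7 |
| Friday's | 10.0 | 19.1 | 62.8 |

(readings scatter by 0.5 percentage points)

We read the target column against the starting-material column. Wednesday's rows from 4.00 min to 6.00 min give 0.0853 /min per charge-minute as a reading, and Friday's rows from 3.00 min to 6.00 min give less, 0.0543 /min. For Wednesday's stretch we take the whole second substrate and the mean target off the partner charge, which leaves [partner] near 0.144 M, with the feed's dilution left out. The capture constant, target made per charge-minute and per unit of [partner], is then 0.593 /M/min.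

The zero of the scale is the count without any reaction: larch's steady feed collects 4.00 min of charge-minutes and cedar 2.0 min, twice as many for larch. Friday's row at 8.00 min shows 69.7% rather than the full charge, so a straight rise gives larch 2.79 min. Larch's second substrate lies between the two runs' charges, so we take their mean constant, 0.0698 /min, and reckon 19.5%.

Cedar starts at [partner] 0.200 M, so its undepleted exposure is 23.7%. If [starting material] and [partner] each fall by about that fraction, the exposure shrinks to 18.1%. Our reckoning thus stands at 19.5% for larch and 18.1% for cedar; held against the margin of 2 percentage points, we call that neither. The forecast differs: 22.5% for larch against 16.5% for cedar, hence larch. “Larch wins because of its longer time.”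

The flasks give 21.8% for larch and 16.6% for cedar, so larch leads.

    starting material + partner → target (k = 0.0100 /M/s)
    second substrate + partner → second product (k = 0.0210 /M/s)
    starting material + second substrate → cross product (k = 0.0120 /M/s)
    partner + target ⇌ idle adduct, settled at all times (K = 5.90 /M)

Our tie fails on both sides, with larch ending above our figure and cedar below it. Cedar ends with 75% of its starting material and 65% of its partner. The root of their product is 69.8%, lower than our 76.3%. Exposure times that root gives 16.5% against the simulated 16.6%. The neighbouring flask is cedar with 1.90 equiv of partner, which starts [partner] at 0.345 M. It ends with 66% of its starting material and 66% of its partner, and the same reckoning gives 27.0%. Its simulated target is 27.0%.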